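## Analysis of the target

Betaethrin H (17) is a diaryl ether of two resorcinol-type benzene rings; it has no ring fusion and no stereocentre, and its only chain is the unbranched palmitoyl group. Ring B is an orcinol unit (3-hydroxy-5-methylphenoxy) joined through oxygen to C2 of ring A. Ring A is 1,2,3,5-tetrasubstituted: C1 carries the CH2O–palmitoyl group, C2 the aryloxy oxygen, C3 a free hydroxyl and C5 a methoxy group, while C4 and C6 are CH. The sensitive groups are the benzylic ester on an electron-rich ring, which is cleaved by hydrogenolysis, hydride and alkoxide, and the two free phenols, which compete in any acylation. The synthesis is hard for three reasons. The ether oxygen sits on the most hindered carbon of ring A, between two ortho substituents on an electron-rich ring, so a late aryl–oxygen coupling is unattractive. The three oxygens of ring A must end as three different groups, and the two oxygens of ring B must be told apart. The primary alcohol must be esterified beside two phenols. The strategy rests on one feature: C1 (carbon substituent), C3 (oxygen) and C5 (oxygen) of ring A form the 1,3,5 pattern of a folded tricarbonyl chain. C2, with its aryloxy group, lies between C1 and C3 and can therefore be the nucleophilic carbon of an aryloxymethyl ketone, and the methylated C5 oxygen can be carried through the open chain as an enol ether.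

## Retrosynthetic reasoning

**Ester C–O bond of 17.** The palmitate is cut first, which gives the triol 15 and palmitic acid 16. The benzylic ester is the most fragile group of the target, so nothing may follow its formation. The forward reaction must acylate the primary hydroxyl and leave both phenols free; a Mitsunobu esterification activates the alcohol and not the acid, so the phenols are not acylated.

**Oxidation level at C1 and the ring B protecting group (15 to 14 to 13).** The CH2OH group of 15 is traced back to the ethyl ester of 14, and the ring B phenol of 14 to the benzyl ether of 13. The order is fixed by the structure. Hydrogenolysis comes while C1 is still an ester, because an electron-rich benzylic alcohol or benzylic ester could itself be hydrogenolysed. Hydride reduction then needs no protection of the phenols.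

**C1–C2 bond of ring A (13 to 11).** Ring A is opened between the ester-bearing carbon and the aryloxy-bearing carbon, which gives the open chain 11. Ring carbon C1 is C2 of the chain, the ketone of an alpha-keto ester, and ring carbon C2 is C7, an aryloxy-substituted methylene beside the C6 ketone. This cut is chosen because it turns the hindered diaryl ether into a plain aryloxyacetyl unit and removes the need for any aryl–oxygen coupling on ring A. It also fixes the oxygen pattern: the C4 enol ether oxygen of 11 becomes the C5 methoxy group and the C6 ketone oxygen becomes the C3 hydroxyl. The forward reaction is an intramolecular aldol addition of C7 to C2, followed by dehydration and enolization to the arene.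

**C5–C6 bond of the chain (11 to 8 and 5).** The chain is cut between the enol ether part and the aryloxymethyl ketone. The N-methoxy-N-methylamide 5 brings C6, C7 and ring B, and the keto ester 8 brings C1 to C5 through its dienolate. The opposite order (aryloxyacetyl unit first, oxalyl unit second) is not used, because the second acylation would then have to choose the gamma-methyl group over the more acidic aryloxy-substituted methylene. In 8 the gamma-methyl group is the only enolizable position, so the site of the new bond is set by the structure and not by the base.

**C2–C3 bond of 8 (8 to 6 and 7).** The keto ester is cut between its ketone and the enol ether carbon, which gives 2-methoxypropene 6 and ethyl chlorooxoacetate 7. Acylation of the enol ether installs the methyl ether on the correct oxygen in the first C–C bond-forming step.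

**Ether bonds of 5 and 3 (5 to 3 and 4; 3 to 1 and 2).** The O–CH2 bond of 5 is cut to the phenol 3 and the chloroacetamide 4, and the benzyl ether of 3 to orcinol 1 and benzyl bromide 2. Both are Williamson alkylations. The only ring B problem, telling its two oxygens apart, is met at the first step on the cheapest material.

## Alternatives that were turned down

**Alternative 1:** Ring B is taken apart instead of ring A. Its C1'–C6' and C2'–C3' bonds are cut (C1' carries the ether oxygen), which leads to the aryl ethynyl ether A2 of a complete ring A phenol and the protected pyranone A3. In the forward direction A2 would add across C3 and C6 of A3 in a [4+2] cycloaddition, and the bridged lactone would aromatize by decarboxylation to the protected diaryl ether A1.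
- For it: the regiochemistry is electronically matched, since the nucleophilic terminal alkyne carbon meets the electrophilic C6 of the pyranone. The ether oxygen is never introduced by coupling at a hindered carbon. The two oxygens of ring B differ from the start, so the statistical mono-protection of 1 in step 1 is avoided; on that point it is stronger than the chosen route.
- Against it: the ring that is built is the one that can be bought as 1. The tetrasubstituted ring A, with three different oxygen substituents, would need a separate multistep synthesis and then conversion into an ynol ether at a phenol with two ortho substituents. Both cycloaddition partners are donor-substituted, so high temperature would be needed, where aryl alkynyl ethers are not robust.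
- Comparison: with the ring A synthesis, the ynol ether formation and three deprotections it is clearly longer. The chosen strategy builds the difficult ring and sets all four of its substituents in one step from a chain made in two steps.

**Alternative 2:** Ring A is cut at three bonds, C2–C3, C3–C4 and C5–C6, which gives the 4-aryloxycyclobutenone A5 and methoxyacetylene A6. On heating, A5 would open to a vinylketene and A6 would add to the ketene by [2+2] cycloaddition. Four-electron ring opening, six-electron electrocyclization and tautomerization would then give the phenol A4 (Danheiser benzannulation).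
- For it: this is the most convergent ring construction, with three C–C bonds in one thermal operation. The hydroxyl (from the ketene carbon) and the methoxy group (from the alkyne) are placed without ambiguity. C1 is already at the alcohol oxidation level, so no hydride reduction is needed. On bond economy and redox economy it is stronger than the chosen route.
- Against it: A5 would have to come from an aryloxyketene and an unactivated propargylic alkyne, a sluggish [2+2] cycloaddition, and it carries an acidic aryloxy-substituted sp3 carbon beside the carbonyl group. A6 is volatile, must be prepared and polymerizes easily. The cascade runs through several pericyclic steps at elevated temperature, each with a competing channel such as ketene dimerization.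
- Comparison: two silyl ethers must still be removed after the key step and the same chemoselective esterification is needed, so nothing is saved at the end. The chosen route reaches 11 in two bond-forming steps from cheap acylating agents and needs only a base for ring closure.

**Alternative 3:** Ring A is first made as a saturated carbocycle. The C1–C6 and C4–C5 bonds are cut, which gives the alpha-aryloxy enone A8 and dimethyl malonate A9. The anion of A9 would add to the beta-carbon of A8 (Michael addition), and the methyl ketone enolate of the adduct would attack a malonate ester (Claisen condensation) to close the cyclohexane-1,3-dione A7.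
- For it: the chemistry is classical and uses only alkoxide bases. C1 arrives with its CH2O substituent at the final oxidation level, so the reduction of step 7 would not be needed; on that point it is as strong or stronger.
- Against it: A8 is a poor Michael acceptor, because the alpha-aryloxy group donates into the enone and the beta-carbon is substituted. A7 is at the dihydro level and has three stereocentres of no value. Three tasks follow: removal of the extra ester group, dehydrogenation to the arene, and methylation of the C5 oxygen only. The last is the real weakness, because the two oxygens of a cyclohexane-1,3-dione exchange roles through its enol tautomers, so nothing in A7 tells the C3 oxygen from the C5 oxygen.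
- Comparison: in the chosen route the methyl group sits on the right oxygen from 6 onwards and ring A leaves the key step already aromatic. The end sequence is at least three steps shorter.

Key step: step 5

Remark: 11 is written as its 2,6-diketo-4-ene tautomer; it is expected to equilibrate with its 3-ene and enol tautomers, which all give the same anions, so the tautomer ratio has no bearing on the route. The transient stereocentres of 10 and 12 and the enolate geometry of 9 are written without configuration.

## Route

Step 1
Reactants: 1 orcinol; 2 benzyl bromide
Product: 3 3-(benzyloxy)-5-methylphenol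
Conditions: 1 (3 equiv), BnBr (1 equiv), K2CO3, acetone, reflux
Reagents that add atoms: benzyl bromide (2), BrCc1ccccc1
Why: Williamson ether synthesis on a symmetric diphenol; with 1 in excess the mono-ether should be the main product, and unreacted 1 is removed by aqueous extraction.

Step 2
Reactants: 3 3-(benzyloxy)-5-methylphenol; 4 2-chloro-N-methoxy-N-methylacetamide
Product: 5 2-[3-(benzyloxy)-5-methylphenoxy]-N-methoxy-N-methylacetamide
Conditions: K2CO3, KI (cat.), DMF, 60 °C
Reagents that add atoms: 2-chloro-N-methoxy-N-methylacetamide (4), CON(C)C(=O)CCl
Why: Williamson alkylation of the phenoxide by an activated alpha-chloro amide; it puts the future diaryl ether oxygen on the carbon that will become C2 of ring A and gives an acyl donor that cannot over-react.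

Step 3
Reactants: 6 2-methoxypropene; 7 ethyl chlorooxoacetate
Product: 8 ethyl (3E)-4-methoxy-2-oxopent-3-enoate
Conditions: pyridine, CH2Cl2, 0 °C to rt
Reagents that add atoms: ethyl chlorooxoacetate (7), CCOC(=O)C(=O)Cl
Why: Electrophilic acylation of an enol ether by an oxalyl chloride half ester, followed by loss of HCl to pyridine, gives the push-pull beta-methoxy enone. The (E) isomer, with the methoxy group trans to the acyl group, is the thermodynamically preferred one.

Step 4
Reactants: 8 ethyl (3E)-4-methoxy-2-oxopent-3-enoate; 5 2-[3-(benzyloxy)-5-methylphenoxy]-N-methoxy-N-methylacetamide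
Product: 11 ethyl (4E)-7-[3-(benzyloxy)-5-methylphenoxy]-4-methoxy-2,6-dioxohept-4-enoate, via lithium dienolate 9 (not isolated), via tetrahedral lithium adduct 10 (not isolated)
Conditions: 8 (1.5 equiv), LiN(SiMe3)2 (1.5 equiv), THF, −78 °C; then 5 (1 equiv), −78 to −20 °C; AcOH quench, buffered aqueous work-up
Reagents that add atoms: none
Why: Vinylogous Claisen-type acylation: the gamma-methyl group is the only enolizable position of 8, and its dienolate 9 reacts through the unhindered terminal carbon, as dienolates of beta-alkoxy-alpha,beta-unsaturated carbonyl compounds do. The chelated adduct 10 of the N-methoxy-N-methylamide releases the ketone only on work-up, so no second acylation can occur, and tautomer equilibration gives 11.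

Step 5
Reactants: 11 ethyl (4E)-7-[3-(benzyloxy)-5-methylphenoxy]-4-methoxy-2,6-dioxohept-4-enoate
Product: 13 ethyl 2-[3-(benzyloxy)-5-methylphenoxy]-3-hydroxy-5-methoxybenzoate, via cyclic aldol 12 (not isolated)
Conditions: DBU (2 equiv), MeCN (0.02 M), 0 °C to rt; then cold 1 M HCl
Reagents that add atoms: none
Why: The amidine base deprotonates 11 reversibly; the resting anion is the dienolate of the doubly activated C3 methylene, but proton transfer through protonated DBU also gives the enolate at C7, the aryloxy-bearing carbon beside the C6 ketone. This enolate adds to the C2 ketone of the alpha-keto ester, the most electrophilic carbonyl of the chain, and forms the C7–C2 bond (C2–C1 of ring A) in a 6-(enolendo)-exo-trig closure to give aldol 12. E1cB loss of water across C2–C7 and enolization of the C6 ketone then give the phenol 13, so the closure is pulled forward by aromatization. The closest known reaction type is the base-mediated aldol cyclization and aromatization of 2,4,6-tricarbonyl chains to resorcinols, the laboratory form of polyketide folding. The two stereocentres of 12 are transient and none remains in 13. C-closure wins over O-closure because attack of the enolate oxygen on C2 gives only a reversible hemiketal that cannot aromatize under base, and the C3 anion has no carbonyl within reach of a five- or six-membered ring. The (4E) enol ether holds C3 and C6 cis so that C2 and C7 can meet, and it fixes the C4 oxygen as the C5 methoxy group and the C6 oxygen as the C3 hydroxyl of ring A. An aprotic base is used so that no alkoxide can exchange the enol ether methoxy group or the ester.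

Step 6
Reactants: 13 ethyl 2-[3-(benzyloxy)-5-methylphenoxy]-3-hydroxy-5-methoxybenzoate
Product: 14 ethyl 3-hydroxy-2-(3-hydroxy-5-methylphenoxy)-5-methoxybenzoate
Conditions: H2 (1 atm), Pd/C (10% palladium on carbon), EtOAc/EtOH, rt
Reagents that add atoms: none
Why: Hydrogenolysis of the aryl benzyl ether; the diaryl ether, the aryl methyl ether and the ester are inert, and C1 is still an ester, so no benzylic C–O bond on ring A is exposed.

Step 7
Reactants: 14 ethyl 3-hydroxy-2-(3-hydroxy-5-methylphenoxy)-5-methoxybenzoate
Product: 15 2-(3-hydroxy-5-methylphenoxy)-3-(hydroxymethyl)-5-methoxyphenol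
Conditions: LiAlH4 (4 equiv), THF, 0 to 40 °C; then H2O, 1 M HCl to pH 3–4, 0 °C
Reagents that add atoms: none
Why: Hydride reduction of the ester to the primary alcohol; the two phenols are deprotonated first and only consume hydride. The ring A phenoxide is meta to the ester, so it neither deactivates it strongly nor opens a quinone methide path to over-reduction.

Step 8
Reactants: 15 2-(3-hydroxy-5-methylphenoxy)-3-(hydroxymethyl)-5-methoxyphenol; 16 palmitic acid
Product: 17 Betaethrin H, [3-hydroxy-2-(3-hydroxy-5-methylphenoxy)-5-methoxyphenyl]methyl hexadecanoate
Conditions: 16 (1.1 equiv), PPh3, DIAD, THF, 0 °C to rt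
Reagents that add atoms: palmitic acid (16), CCCCCCCCCCCCCCCC(=O)O
Why: Mitsunobu esterification activates the primary benzylic alcohol as an oxyphosphonium ion, which the carboxylate displaces. The carboxylic acid is far more acidic than the phenols and is the pronucleophile, so the phenols stay free; the ring A phenol is meta to the benzylic carbon, so no quinone methide can form.

## Compound list

1 | orcinol (5-methylbenzene-1,3-diol) | Cc1cc(O)cc(O)c1 | starting material
2 | benzyl bromide | BrCc1ccccc1 | starting material
3 | 3-(benzyloxy)-5-methylphenol | Cc1cc(O)cc(OCc2ccccc2)c1 | intermediate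
4 | 2-chloro-N-methoxy-N-methylacetamide | CON(C)C(=O)CCl | starting material
5 | 2-[3-(benzyloxy)-5-methylphenoxy]-N-methoxy-N-methylacetamide | CON(C)C(=O)COc1cc(C)cc(OCc2ccccc2)c1 | intermediate
6 | 2-methoxypropene | COC(C)=C | starting material
7 | ethyl chlorooxoacetate | CCOC(=O)C(=O)Cl | starting material
8 | ethyl (3E)-4-methoxy-2-oxopent-3-enoate | CCOC(=O)C(=O)/C=C(\C)OC | intermediate
9 | lithium 1-ethoxy-4-methoxy-1-oxopenta-2,4-dien-2-olate (not isolated; enolate geometry not defined) | [Li+].CCOC(=O)C([O-])=CC(OC)=C | intermediate
10 | lithium 1-[3-(benzyloxy)-5-methylphenoxy]-7-ethoxy-4-methoxy-2-[methoxy(methyl)amino]-6,7-dioxohept-4-en-2-olate (not isolated; racemic) | [Li+].CCOC(=O)C(=O)C=C(OC)CC([O-])(COc1cc(C)cc(OCc2ccccc2)c1)N(C)OC | intermediate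
11 | ethyl (4E)-7-[3-(benzyloxy)-5-methylphenoxy]-4-methoxy-2,6-dioxohept-4-enoate | CCOC(=O)C(=O)C/C(OC)=C\C(=O)COc1cc(C)cc(OCc2ccccc2)c1 | intermediate
12 | ethyl 2-[3-(benzyloxy)-5-methylphenoxy]-1-hydroxy-5-methoxy-3-oxocyclohex-4-ene-1-carboxylate (not isolated; mixture of diastereomers) | CCOC(=O)C1(O)CC(OC)=CC(=O)C1Oc1cc(C)cc(OCc2ccccc2)c1 | intermediate
13 | ethyl 2-[3-(benzyloxy)-5-methylphenoxy]-3-hydroxy-5-methoxybenzoate | CCOC(=O)c1cc(OC)cc(O)c1Oc1cc(C)cc(OCc2ccccc2)c1 | intermediate
14 | ethyl 3-hydroxy-2-(3-hydroxy-5-methylphenoxy)-5-methoxybenzoate | CCOC(=O)c1cc(OC)cc(O)c1Oc1cc(C)cc(O)c1 | intermediate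
15 | 2-(3-hydroxy-5-methylphenoxy)-3-(hydroxymethyl)-5-methoxyphenol | OCc1cc(OC)cc(O)c1Oc1cc(C)cc(O)c1 | intermediate
16 | palmitic acid (hexadecanoic acid) | CCCCCCCCCCCCCCCC(=O)O | starting material
17 | Betaethrin H, [3-hydroxy-2-(3-hydroxy-5-methylphenoxy)-5-methoxyphenyl]methyl hexadecanoate | CCCCCCCCCCCCCCCC(=O)OCc1cc(OC)cc(O)c1Oc1cc(C)cc(O)c1 | target

## Step count and least certain steps

Total: 8 steps. Longest linear sequence: 7 steps (1, 2, 4, 5, 6, 7, 8); step 3 is a one-step side branch.

**Step 5 (key step).** The most likely failure is that the chain rests as the stabilized dienolate of the C3 methylene, in which C2 is part of the anion, so that ring closure is slow. Intermolecular aldol condensation onto the alpha-keto ester, or O-closure followed by loss of methanol to a 4-pyranone on acidic work-up, could then consume the chain.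

Fallback, from 11 back to 13, closing the same bond by a pericyclic reaction instead of an aldol addition: 11 is treated with tert-butyldimethylsilyl triflate and Et3N in CH2Cl2 at 0 °C to give ethyl (4E)-7-[3-(benzyloxy)-5-methylphenoxy]-2,6-bis(tert-butyldimethylsilyloxy)-4-methoxyhepta-2,4,6-trienoate F1, whose central double bond keeps C3 and C6 cis. Heating in toluene at 80–110 °C should bring about a disrotatory six-electron electrocyclization to ethyl 6-[3-(benzyloxy)-5-methylphenoxy]-1,5-bis(tert-butyldimethylsilyloxy)-3-methoxycyclohexa-2,4-diene-1-carboxylate F2. F2 aromatizes by loss of silanol across the new bond to ethyl 2-[3-(benzyloxy)-5-methylphenoxy]-3-(tert-butyldimethylsilyloxy)-5-methoxybenzoate F3. Bu4NF in THF then removes the aryl silyl ether and gives 13.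

**Step 4.** The stabilized dienolate 9 may add too slowly to the amide, may react through C3 instead of the terminal carbon, or 8 may condense with its own keto group before 5 is added.

Fallback, from 3 and 8 back to 11, using a neutral silyl dienol ether and an acid chloride instead of a lithium dienolate and an amide: 3 is alkylated with bromoacetic acid in aqueous NaOH to give [3-(benzyloxy)-5-methylphenoxy]acetic acid F4, which oxalyl chloride with catalytic DMF converts into [3-(benzyloxy)-5-methylphenoxy]acetyl chloride F5. Separately, 8 is silylated with tert-butyldimethylsilyl triflate and Et3N to give ethyl 2-(tert-butyldimethylsilyloxy)-4-methoxypenta-2,4-dienoate F6. F5 and F6 are combined in CH2Cl2 at −78 °C to rt (with catalytic ZnCl2 if needed); acylation at the terminal carbon of the diene and loss of the silyl group give 11.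

**Step 8.** The activated benzylic carbon may be attacked by a phenol of a second molecule in place of the carboxylate, which would give benzyl aryl ethers and oligomers; separating the lipophilic product from the phosphine oxide may also cost material.

Fallback, from 15 back to 17, by full acylation and selective cleavage instead of selective acylation: 15 is acylated with palmitoyl chloride (3.5 equiv), pyridine and catalytic DMAP to give [3-(hexadecanoyloxy)-2-[3-(hexadecanoyloxy)-5-methylphenoxy]-5-methoxyphenyl]methyl hexadecanoate F7. Pyrrolidine (2.2 equiv) in CH2Cl2 at 0 °C then cleaves the two aryl esters by aminolysis, which is much faster for aryl than for alkyl esters, and leaves 17.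

**Step 1.** The statistical alkylation may give too much bis-benzyl ether and some C-benzylation of the very nucleophilic ring, so that the supply of 3 is poor.

Fallback, from 1 back to 3, by exhaustive alkylation and single dealkylation: 1 is treated with an excess of 2 and K2CO3 in DMF to give 1,3-bis(benzyloxy)-5-methylbenzene F8. NaSEt (1.2 equiv) in DMF at 110 °C removes one benzyl group by attack at the benzylic carbon; the phenoxide formed makes the second aryloxide a far poorer leaving group, so the reaction should stop at 3.

## Further compounds

F1 | step 5 | ethyl (4E)-7-[3-(benzyloxy)-5-methylphenoxy]-2,6-bis(tert-butyldimethylsilyloxy)-4-methoxyhepta-2,4,6-trienoate | CCOC(=O)C(O[Si](C)(C)C(C)(C)C)=C/C(OC)=C\C(O[Si](C)(C)C(C)(C)C)=COc1cc(C)cc(OCc2ccccc2)c1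
F2 | step 5 | ethyl 6-[3-(benzyloxy)-5-methylphenoxy]-1,5-bis(tert-butyldimethylsilyloxy)-3-methoxycyclohexa-2,4-diene-1-carboxylate (mixture of diastereomers) | CCOC(=O)C1(O[Si](C)(C)C(C)(C)C)C=C(OC)C=C(O[Si](C)(C)C(C)(C)C)C1Oc1cc(C)cc(OCc2ccccc2)c1
F3 | step 5 | ethyl 2-[3-(benzyloxy)-5-methylphenoxy]-3-(tert-butyldimethylsilyloxy)-5-methoxybenzoate | CCOC(=O)c1cc(OC)cc(O[Si](C)(C)C(C)(C)C)c1Oc1cc(C)cc(OCc2ccccc2)c1
F4 | step 4 | [3-(benzyloxy)-5-methylphenoxy]acetic acid | OC(=O)COc1cc(C)cc(OCc2ccccc2)c1
F5 | step 4 | [3-(benzyloxy)-5-methylphenoxy]acetyl chloride | ClC(=O)COc1cc(C)cc(OCc2ccccc2)c1
F6 | step 4 | ethyl 2-(tert-butyldimethylsilyloxy)-4-methoxypenta-2,4-dienoate (enol ether geometry not defined) | CCOC(=O)C(O[Si](C)(C)C(C)(C)C)=CC(OC)=C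
F7 | step 8 | [3-(hexadecanoyloxy)-2-[3-(hexadecanoyloxy)-5-methylphenoxy]-5-methoxyphenyl]methyl hexadecanoate | CCCCCCCCCCCCCCCC(=O)OCc1cc(OC)cc(OC(=O)CCCCCCCCCCCCCCC)c1Oc1cc(C)cc(OC(=O)CCCCCCCCCCCCCCC)c1
F8 | step 1 | 1,3-bis(benzyloxy)-5-methylbenzene | Cc1cc(OCc2ccccc2)cc(OCc2ccccc2)c1
A1 | alternative 1 | tert-butyl({5-methoxy-3-(methoxymethoxy)-2-[3-(methoxymethoxy)-5-methylphenoxy]phenyl}methoxy)dimethylsilane | COCOc1cc(C)cc(Oc2c(CO[Si](C)(C)C(C)(C)C)cc(OC)cc2OCOC)c1
A2 | alternative 1 | tert-butyl{[2-(ethynyloxy)-5-methoxy-3-(methoxymethoxy)phenyl]methoxy}dimethylsilane | C#COc1c(CO[Si](C)(C)C(C)(C)C)cc(OC)cc1OCOC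
A3 | alternative 1 | 4-(methoxymethoxy)-6-methyl-2H-pyran-2-one | COCOC1=CC(=O)OC(C)=C1
A4 | alternative 2 | 2-[3-(tert-butyldimethylsilyloxy)-5-methylphenoxy]-3-[(tert-butyldimethylsilyloxy)methyl]-5-methoxyphenol | COc1cc(O)c(Oc2cc(C)cc(O[Si](C)(C)C(C)(C)C)c2)c(CO[Si](C)(C)C(C)(C)C)c1
A5 | alternative 2 | 4-[3-(tert-butyldimethylsilyloxy)-5-methylphenoxy]-3-[(tert-butyldimethylsilyloxy)methyl]cyclobut-2-en-1-one (racemic) | O=C1C=C(CO[Si](C)(C)C(C)(C)C)C1Oc1cc(C)cc(O[Si](C)(C)C(C)(C)C)c1
A6 | alternative 2 | methoxyacetylene (methoxyethyne) | COC#C
A7 | alternative 3 | methyl 5-[3-(benzyloxy)-5-methylphenoxy]-6-[(tert-butyldimethylsilyloxy)methyl]-2,4-dioxocyclohexane-1-carboxylate (mixture of diastereomers) | COC(=O)C1C(=O)CC(=O)C(Oc2cc(C)cc(OCc3ccccc3)c2)C1CO[Si](C)(C)C(C)(C)C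
A8 | alternative 3 | 3-[3-(benzyloxy)-5-methylphenoxy]-5-(tert-butyldimethylsilyloxy)pent-3-en-2-one (double bond geometry not defined) | CC(=O)C(Oc1cc(C)cc(OCc2ccccc2)c1)=CCO[Si](C)(C)C(C)(C)C
A9 | alternative 3 | dimethyl malonate | COC(=O)CC(=O)OC
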